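## Retrosynthetic overview

- **Feature:** the C8 ketone, C7, C11 with its methyl C13, and the ester carbon C12, all attached to ring B, have the connectivity and oxygen pattern of a 3-methylfuran fused to ring B across C7–C8 that has been oxidised at C8 and C12 and opened.
- **Endgame:** target ⇐ 6α-formate of the (Z)-8-oxo-7(11)-en-12-oate (palladium–formate transposition puts H on C11 and moves the alkene to C6–C7) ⇐ singlet-oxygen opening and O-methylation of a 3β-angeloyloxy-6α-hydroxyfuranoeremophilane.
- **Key disconnection C6–C7:** tricyclic furyl ketone ⇐ ring A acid with CO2H (C6) on C5 and a (4-methylfuran-2-yl)methyl group on C10. An intramolecular Friedel–Crafts acylation closes ring B.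
- **Ring A acid** ⇐ Negishi coupling (C8–C9) of a C9 zinc reagent and 2-bromo-4-methylfuran ⇐ enantioselective Diels–Alder adduct of tiglaldehyde and silylated pentadienol (sets C4, C5, C10). The C3 oxygen comes from allylic oxidation and hydride reduction.
- **Ring order:** furan (bought), ring A (cycloaddition), ring B (acylation). The furan ring is opened at the end.

Key step: step 13

Convention: eremophilane numbering is used for every intermediate (ring A = C1–C5 and C10; ring B = C5–C10; C14 on C5, C15 on C4). β is the face that carries C14 and C15.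

Assumption: the sense of induction in step 2 follows the formyl C–H···O binding model for 2-substituted enals, under which the (R)-prolinol-derived catalyst leaves the Si face of C5 of tiglaldehyde open.

## Route

Step 1
Reactants: 1 (E)-penta-2,4-dien-1-ol
Product: 2 (E)-tert-butyldimethyl(penta-2,4-dienyloxy)silane
Conditions: TBSCl, imidazole, CH2Cl2, 0 °C → rt
Reagents that add atoms: tert-butyldimethylsilyl chloride, CC(C)(C)[Si](C)(C)Cl
Why: Imidazole-assisted silylation of a primary alcohol gives an ether that keeps the diene electron-rich and tolerates the Lewis acid of step 2; no stereocentre is formed.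

Step 2
Reactants: 2 (E)-tert-butyldimethyl(penta-2,4-dienyloxy)silane; 3 tiglaldehyde
Product: 4 4β,5β-dimethyl-10α-[(tert-butyldimethylsilyloxy)methyl]cyclohex-1-ene-5α-carbaldehyde (ring A aldehyde)
Conditions: (R)-oxazaborolidinium triflimide [from (R)-α,α-diphenylprolinol and tri-o-tolylboroxine, then Tf2NH] (20 mol%), CH2Cl2, −40 → −20 °C
Reagents that add atoms: none
Why: In this catalytic enantioselective Diels–Alder reaction the cationic boron Lewis acid binds the formyl group of the s-trans enal and covers the Re face of C5, and the diene adds "ortho" (C10 to C5, C3 to C4) and endo, so the E geometry of 3 places C15 cis to C14, the endo rule places CH2OTBS cis to CHO, and the catalyst fixes the absolute configuration of C4, C5 and C10.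

Step 3
Reactants: 4 ring A aldehyde
Product: 5 4β,5β-dimethyl-10α-(TBSO-methyl)cyclohex-1-ene-5α-carboxylic acid
Conditions: NaClO2, NaH2PO4, 2-methylbut-2-ene, t-BuOH/H2O, 0 °C → rt
Reagents that add atoms: sodium chlorite, [Na+].[O-]Cl=O
Why: The Pinnick oxidation converts the non-enolisable aldehyde into the acid while 2-methylbut-2-ene removes HOCl, so the alkene, the silyl ether and all stereocentres are untouched.

Step 4
Reactants: 5 ring A alkene acid
Product: 6 methyl 4β,5β-dimethyl-10α-(TBSO-methyl)cyclohex-1-ene-5α-carboxylate
Conditions: MeI, K2CO3, DMF, rt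
Reagents that add atoms: iodomethane, CI
Why: SN2 O-alkylation of the carboxylate avoids attack at the hindered carbonyl and masks C6 as an ester that can later be cleaved at its methyl carbon.

Step 5
Reactants: 6 ring A alkene ester
Product: 7 methyl 4β,5β-dimethyl-3-oxo-10α-(TBSO-methyl)cyclohex-1-ene-5α-carboxylate
Conditions: Rh2(cap)4 (cap = caprolactamate, 1 mol%), t-BuOOH (70% aq.), 1,2-dichloroethane, 40 °C, no base
Reagents that add atoms: tert-butyl hydroperoxide, CC(C)(C)OO
Why: In this radical allylic oxidation (tert-butylperoxyl chain) only the C3 methylene offers an accessible allylic C–H, because C10–H is tertiary and buried between C5 and the silyloxymethyl group, and capture of the C1–C3 allyl radical at C3, next to the small C15 methyl rather than next to C10, should predominate; the 1-oxo isomer is the expected by-product and is removed by chromatography.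

Step 6
Reactants: 7 ring A enone ester
Product: 8 methyl 4β,5β-dimethyl-3-oxo-10α-(TBSO-methyl)cyclohexane-5α-carboxylate
Conditions: H2 (1 atm), Pd/C, EtOAc, rt
Reagents that add atoms: none
Why: Heterogeneous hydrogenation saturates the disubstituted C1=C2 bond under neutral conditions, so the epimerisable C4 next to the ketone is not disturbed and no stereocentre is created.

Step 7
Reactants: 8 ring A ketone ester
Product: 9 methyl 3β-hydroxy-4β,5β-dimethyl-10α-(TBSO-methyl)cyclohexane-5α-carboxylate
Conditions: LiBH(s-Bu)3, THF, −78 °C; then H2O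
Reagents that add atoms: none
Why: The bulky hydride should attack C3 from the α face, away from the adjacent C15 and the 1,3-related C14 (equatorial attack on the conformer with equatorial C15), giving the 3β-alcohol cis to C15 as in the 2-methylcyclohexanone to cis-2-methylcyclohexanol case, and any 3α-epimer would lactonise onto C6 and be separated.

Step 8
Reactants: 9 ring A 3β-alcohol
Product: 10 methyl 3β-acetoxy-4β,5β-dimethyl-10α-(TBSO-methyl)cyclohexane-5α-carboxylate
Conditions: Ac2O, pyridine, DMAP (cat.), CH2Cl2, rt
Reagents that add atoms: acetic anhydride, CC(=O)OC(C)=O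
Why: DMAP-catalysed acylation installs an ester that withstands the bromination, the zinc chemistry and the tin Lewis acid of the key step, with retention at C3.

Step 9
Reactants: 10 ring A acetate silyl ether
Product: 11 methyl 3β-acetoxy-10α-(bromomethyl)-4β,5β-dimethylcyclohexane-5α-carboxylate
Conditions: Ph3PBr2, CH2Cl2, 0 °C → rt
Reagents that add atoms: dibromotriphenylphosphorane, BrP(Br)(c1ccccc1)(c1ccccc1)c1ccccc1
Why: This Appel-type direct conversion of a TBS ether (phosphonium activation of the ether oxygen, then SN2 attack of bromide at primary C9) avoids the free γ-hydroxy ester, which would lactonise onto C6.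

Step 10
Reactants: 12 3-methylfuran
Product: 14 2-bromo-4-methylfuran, via 4-methyl-2-furyllithium 13 (not isolated)
Conditions: n-BuLi, TMEDA, Et2O, −78 → 0 °C; BrCH2CH2Br, −78 °C → rt
Reagents that add atoms: 1,2-dibromoethane, BrCCBr
Why: Kinetic α-lithiation of the furan should occur for steric reasons at the α-position remote from the methyl group, and the furyllithium then takes bromine from 1,2-dibromoethane with loss of ethene; the minor 2-bromo-3-methyl isomer is removed by distillation.

Step 11
Reactants: 11 ring A bromide; 14 2-bromo-4-methylfuran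
Product: 16 methyl 3β-acetoxy-4β,5β-dimethyl-10α-[(4-methylfuran-2-yl)methyl]cyclohexane-5α-carboxylate, via alkylzinc bromide 15 (not isolated)
Conditions: Zn dust, I2 (5 mol%), DMA, 70 °C; then 14, Pd(OAc)2 (2 mol%), SPhos (4 mol%), THF, rt
Reagents that add atoms: none
Why: In this Negishi coupling, zinc insertion is insensitive to the β-branching at C9, the γ-zincio ester is a stable reagent class that tolerates both esters, and sp3–sp2 coupling forms C8–C9 without touching a stereocentre.

Step 12
Reactants: 16 furylmethyl methyl ester
Product: 17 3β-acetoxy-4β,5β-dimethyl-10α-[(4-methylfuran-2-yl)methyl]cyclohexane-5α-carboxylic acid (ring A acid)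
Conditions: LiI, 2,4,6-collidine, reflux (N2); then cold 1 M HCl
Reagents that add atoms: none
Why: Nucleophilic ester cleavage (SN2 attack of iodide at the ester methyl carbon) frees the hindered acid, while the secondary acetate, which offers no unhindered alkyl carbon, survives.

Step 13
Reactants: 17 ring A acid
Product: 19 3β-acetoxy-10βH-furanoeremophilan-6-one, via acid chloride 18 (not isolated)
Conditions: 1-chloro-N,N,2-trimethylprop-1-en-1-amine, CH2Cl2, 0 °C → rt; then SnCl4 (2.5 equiv), CH2Cl2 (0.005 M), −78 → −30 °C
Reagents that add atoms: none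
Why: The acid is converted into 18 under neutral conditions (no HCl and no formylating agent near the furan), SnCl4 ionises it to the acylium ion, furan carbon C7 attacks C6, and loss of the C7 proton restores the aromatic ring; this is an intramolecular Friedel–Crafts acylation whose closest precedent is the cyclisation of 4-(2-furyl)butanoyl chlorides to 6,7-dihydrobenzofuran-4(5H)-ones. Ring B closes as a six-membered ring, exo with respect to the C6 carbonyl (its oxygen stays outside the ring), and the nucleophilic C7=C8 bond ends up inside the ring. No stereocentre is formed, and C3, C4, C5 and C10 are untouched because C5 is quaternary and cannot enolise. The step needs attack at the β-carbon C7 although the free α-carbon C12 is intrinsically the more nucleophilic site: the C5–C10–C9 tether lets C6 reach only C7, C8 is occupied by C9, and high dilution suppresses intermolecular acylation at C12. The C8 alkyl group and the C11 methyl group both activate C7. Low temperature and the mild tin Lewis acid are chosen so that capture by the furan is faster than loss of CO from the tertiary acylium ion and than acid damage to the furan.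

Step 14
Reactants: 19 tricyclic furyl ketone
Product: 20 3β-acetoxy-10βH-furanoeremophilan-6α-ol
Conditions: LiBH(s-Bu)3, THF, −78 → −20 °C; then H2O
Reagents that add atoms: none
Why: In the cis-fused ketone the α face is concave (C1 is syn-axial to C6), so the bulky hydride should attack equatorially from the convex β face despite the adjacent C14, as it does in 4,4-dimethyl-3-oxo triterpenoids, giving the axial 6α-alcohol whose configuration later decides C11.

Step 15
Reactants: 20 6α-hydroxy acetate
Product: 21 10βH-furanoeremophilane-3β,6α-diol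
Conditions: K2CO3 (cat.), MeOH, rt
Reagents that add atoms: none
Why: Base-catalysed transesterification removes the acetate at a stage where no base-sensitive stereocentre exists, and the acid-labile furyl carbinol is safe in base.

Step 16
Reactants: 21 3β,6α-diol; 22 angelic acid
Product: 24 3β-angeloyloxy-10βH-furanoeremophilan-6α-ol, via mixed anhydride 23 (not isolated)
Conditions: 22, 2,4,6-Cl3C6H2COCl, Et3N, toluene, rt; then 21, 80 °C, no DMAP
Reagents that add atoms: none
Why: A Yamaguchi-type mixed-anhydride esterification run without a nucleophilic catalyst keeps the Z geometry of the angelate, and the C3 hydroxyl reacts in preference to the C6 carbinol, which is neopentyl and flanked by the furan bearing C13.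

Step 17
Reactants: 24 furan angelate
Product: 26 3β-angeloyloxy-6α,8β-dihydroxy-10βH-eremophil-7(11)-en-12,8α-olide, via furan endoperoxide 25 (not isolated)
Conditions: O2, tetraphenylporphyrin (cat.), visible light, CH2Cl2, −78 °C; then i-Pr2NEt, −78 °C → rt
Reagents that add atoms: dioxygen, O=O
Why: Singlet oxygen adds [4+2] across C8 and C12 from the convex β face, and the base triggers a Kornblum–DeLaMare fragmentation in which only C12 carries a hydrogen, so C12 becomes the lactone carbonyl and C8 the hemiketal; the trialkylfuran reacts far faster than the electron-poor angelate alkene, and the C8 centre is lost again in step 18.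

Step 18
Reactants: 26 hydroxybutenolide
Product: 28 methyl (Z)-3β-angeloyloxy-6α-hydroxy-8-oxo-10βH-eremophil-7(11)-en-12-oate, via open keto acid 27 (not isolated)
Conditions: TMSCHN2, toluene/MeOH 4:1, 0 °C
Reagents that add atoms: trimethylsilyldiazomethane, C[Si](C)(C)C=[N+]=[N-]
Why: The hydroxybutenolide is the ring tautomer (pseudo-acid) of keto acid 27, and neutral O-methylation of the carboxyl group traps the open form as the normal ester, with the Z geometry (C12 cis to C8) inherited from the ring.

Step 19
Reactants: 28 6α-hydroxy keto ester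
Product: 29 methyl (Z)-3β-angeloyloxy-6α-formyloxy-8-oxo-10βH-eremophil-7(11)-en-12-oate
Conditions: acetic formic anhydride (preformed), pyridine, CH2Cl2, 0 °C
Reagents that add atoms: acetic formic anhydride, CC(=O)OC=O
Why: O-formylation with the smallest available acyl donor reaches the hindered allylic alcohol with retention at C6, and allylic strain against C13 keeps the new ester pseudo-axial.

Step 20
Reactants: 29 6α-formate
Product: 30 methyl (3S,4R,5R,10R,11R)-3β-angeloyloxy-8-oxoeremophil-6-en-12-oate (target)
Conditions: Pd(acac)2 (10 mol%), n-Bu3P (10 mol%), THF, rt → 40 °C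
Reagents that add atoms: none
Why: Proposed new method: zerovalent palladium formed from Pd(acac)2 and n-Bu3P should ionise the pseudo-axial 6α-formate from the β face, the bound formate loses CO2, and the palladium hydride delivers H to C11 on that same β face, which for the fixed Z alkene (C12 cis to C8) gives 11R and moves the alkene to C6–C7; the closest known reaction is the palladium–formate hydrogenolysis of cyclic allylic formates and carbonates bearing an exocyclic tetrasubstituted alkene with 1,3-chirality transfer (steroid C16 to C20), and what is new is an allyl unit with a ketone on its central carbon and an ester on the terminus that must accept hydride.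

## Compound list

1 | (E)-penta-2,4-dien-1-ol | C=C/C=C/CO | starting material
2 | (E)-tert-butyldimethyl(penta-2,4-dienyloxy)silane | C=C/C=C/CO[Si](C)(C)C(C)(C)C | intermediate
3 | tiglaldehyde, (E)-2-methylbut-2-enal | C/C=C(\C)C=O | starting material
4 | ring A aldehyde | C1C=C[C@H](CO[Si](C)(C)C(C)(C)C)[C@](C)(C=O)[C@H]1C | intermediate
5 | ring A alkene acid | C1C=C[C@H](CO[Si](C)(C)C(C)(C)C)[C@](C)(C(=O)O)[C@H]1C | intermediate
6 | ring A alkene methyl ester | C1C=C[C@H](CO[Si](C)(C)C(C)(C)C)[C@](C)(C(=O)OC)[C@H]1C | intermediate
7 | ring A 3-oxo-1-ene ester | O=C1C=C[C@H](CO[Si](C)(C)C(C)(C)C)[C@](C)(C(=O)OC)[C@H]1C | intermediate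
8 | ring A 3-ketone ester | O=C1CC[C@H](CO[Si](C)(C)C(C)(C)C)[C@](C)(C(=O)OC)[C@H]1C | intermediate
9 | ring A 3β-alcohol | O[C@H]1CC[C@H](CO[Si](C)(C)C(C)(C)C)[C@](C)(C(=O)OC)[C@H]1C | intermediate
10 | ring A 3β-acetate | CC(=O)O[C@H]1CC[C@H](CO[Si](C)(C)C(C)(C)C)[C@](C)(C(=O)OC)[C@H]1C | intermediate
11 | ring A C9 bromide | CC(=O)O[C@H]1CC[C@H](CBr)[C@](C)(C(=O)OC)[C@H]1C | intermediate
12 | 3-methylfuran | Cc1ccoc1 | starting material
13 | 4-methyl-2-furyllithium | [Li]c1cc(C)co1 | intermediate
14 | 2-bromo-4-methylfuran | Brc1cc(C)co1 | intermediate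
15 | ring A C9 zinc bromide | CC(=O)O[C@H]1CC[C@H](C[Zn]Br)[C@](C)(C(=O)OC)[C@H]1C | intermediate
16 | furylmethyl methyl ester | CC(=O)O[C@H]1CC[C@H](Cc2cc(C)co2)[C@](C)(C(=O)OC)[C@H]1C | intermediate
17 | ring A acid (key-step precursor) | CC(=O)O[C@H]1CC[C@H](Cc2cc(C)co2)[C@](C)(C(=O)O)[C@H]1C | intermediate
18 | ring A acid chloride | CC(=O)O[C@H]1CC[C@H](Cc2cc(C)co2)[C@](C)(C(=O)Cl)[C@H]1C | intermediate
19 | 3β-acetoxy-10βH-furanoeremophilan-6-one | CC(=O)O[C@H]1CC[C@@H]2Cc3occ(C)c3C(=O)[C@]2(C)[C@H]1C | intermediate
20 | 3β-acetoxy-10βH-furanoeremophilan-6α-ol | CC(=O)O[C@H]1CC[C@@H]2Cc3occ(C)c3[C@H](O)[C@]2(C)[C@H]1C | intermediate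
21 | 10βH-furanoeremophilane-3β,6α-diol | O[C@H]1CC[C@@H]2Cc3occ(C)c3[C@H](O)[C@]2(C)[C@H]1C | intermediate
22 | angelic acid | C/C=C(/C)C(=O)O | starting material
23 | angelic 2,4,6-trichlorobenzoic anhydride | C/C=C(/C)C(=O)OC(=O)c1c(Cl)cc(Cl)cc1Cl | intermediate
24 | 3β-angeloyloxy-10βH-furanoeremophilan-6α-ol | C/C=C(/C)C(=O)O[C@H]1CC[C@@H]2Cc3occ(C)c3[C@H](O)[C@]2(C)[C@H]1C | intermediate
25 | 8β,12β-epidioxide of 24 (furan endoperoxide) | C/C=C(/C)C(=O)O[C@H]1CC[C@@H]2C[C@]34OO[C@H](O3)C(C)=C4[C@H](O)[C@]2(C)[C@H]1C | intermediate
26 | 3β-angeloyloxy-6α,8β-dihydroxy-10βH-eremophil-7(11)-en-12,8α-olide | C/C=C(/C)C(=O)O[C@H]1CC[C@@H]2C[C@]3(O)OC(=O)C(C)=C3[C@H](O)[C@]2(C)[C@H]1C | intermediate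
27 | (Z)-3β-angeloyloxy-6α-hydroxy-8-oxo-10βH-eremophil-7(11)-en-12-oic acid | C/C=C(/C)C(=O)O[C@H]1CC[C@@H]2CC(=O)/C(=C(/C)C(=O)O)[C@H](O)[C@]2(C)[C@H]1C | intermediate
28 | methyl ester of 27 | C/C=C(/C)C(=O)O[C@H]1CC[C@@H]2CC(=O)/C(=C(/C)C(=O)OC)[C@H](O)[C@]2(C)[C@H]1C | intermediate
29 | 6α-formate of 28 | C/C=C(/C)C(=O)O[C@H]1CC[C@@H]2CC(=O)/C(=C(/C)C(=O)OC)[C@H](OC=O)[C@]2(C)[C@H]1C | intermediate
30 | methyl (11R)-3β-angeloyloxy-8-oxo-10βH-eremophil-6-en-12-oate | C/C=C(/C)C(=O)O[C@H]1CC[C@@H]2CC(=O)C([C@@H](C)C(=O)OC)=C[C@]2(C)[C@H]1C | target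

## Step count and risks

Total steps: 20. Longest linear sequence: 19 (steps 1–9 and 11–20; step 10 is a side branch).

**Step 20 (Proposed new method).**
- What may go wrong: no ionisation at the neopentyl C6; hydride transfer to C6 instead of C11; migration of palladium to the ester oxygen with loss of facial memory; phosphine-induced Z/E isomerisation of the very electrophilic alkene.
- Fallback, from 29 back to 30, replaces the π-allyl chemistry by conjugate reduction and β-elimination. Copper hydride generated from Cu(OAc)2·H2O, 1,2-bis(diphenylphosphino)benzene and PMHS with t-BuOH in toluene at 0 °C should add hydride to C11, the β-carbon of the C8 enone. Attack should come from the β face, anti to the pseudo-axial 6α-formate.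
- Protonation of the enolate then gives methyl (11R)-3β-angeloyloxy-6α-formyloxy-8-oxo-10βH-eremophilan-12-oate F1. Brief exposure to Et3N in CH2Cl2 at 0 °C removes formic acid by an E1cB path and gives 30.

**Step 13 (key step).**
- What may go wrong: loss of CO from the tertiary acylium ion; acid-induced polymerisation of the furan; intermolecular acylation at the free C12.
- Fallback, from 17 back to 19, forms the same bond with an iminium electrophile instead of an acylium ion. Acid chloride 18 and Me2NH give the N,N-dimethylamide of the ring A acid F2.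
- Tf2O and 2-fluoropyridine in CH2Cl2 (−78 → 0 °C) activate the amide, and C7 attacks in an intramolecular Vilsmeier–Haack-type acylation. This path cannot decarbonylate and needs no Lewis acid. It gives the tricyclic C6 dimethyliminium triflate F3, and aqueous NaHCO3 hydrolyses this to 19.

**Step 14.**
- What may go wrong: attack of the hydride on the concave α face (axial attack), or no reduction of the hindered, vinylogous-ester-like ketone.
- Fallback, from 19 back to 21, accepts axial attack and inverts afterwards. A small hydride (NaBH4, CeCl3·7H2O, MeOH, 0 °C) gives 3β-acetoxy-10βH-furanoeremophilan-6β-ol F4.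
- A Mitsunobu reaction (4-nitrobenzoic acid, PPh3, DIAD, toluene) ionises the furan-stabilised C6 within the ion pair. The carboxylate enters from the α face, which the departing phosphine oxide leaves open and which the hydride had preferred, giving 3β-acetoxy-10βH-furanoeremophilan-6α-yl 4-nitrobenzoate F5.
- K2CO3 in MeOH removes both esters and gives 21.

## Further compounds

F1 | step 20 | methyl (11R)-3β-angeloyloxy-6α-formyloxy-8-oxo-10βH-eremophilan-12-oate (C7 not defined, lost in the elimination) | C/C=C(/C)C(=O)O[C@H]1CC[C@@H]2CC(=O)C([C@@H](C)C(=O)OC)[C@H](OC=O)[C@]2(C)[C@H]1C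
F2 | step 13 | N,N-dimethylamide of the ring A acid | CC(=O)O[C@H]1CC[C@H](Cc2cc(C)co2)[C@](C)(C(=O)N(C)C)[C@H]1C
F3 | step 13 | tricyclic C6 dimethyliminium triflate | CC(=O)O[C@H]1CC[C@@H]2Cc3occ(C)c3C(=[N+](C)C)[C@]2(C)[C@H]1C.[O-]S(=O)(=O)C(F)(F)F
F4 | step 14 | 3β-acetoxy-10βH-furanoeremophilan-6β-ol | CC(=O)O[C@H]1CC[C@@H]2Cc3occ(C)c3[C@@H](O)[C@]2(C)[C@H]1C
F5 | step 14 | 3β-acetoxy-10βH-furanoeremophilan-6α-yl 4-nitrobenzoate | CC(=O)O[C@H]1CC[C@@H]2Cc3occ(C)c3[C@H](OC(=O)c4ccc(cc4)[N+](=O)[O-])[C@]2(C)[C@H]1C
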